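**Retrosynthetic overview**
- The target comes from a last-step deoxygenation that turns a spare bridgehead epoxyprenyl arm back into the prenyl group.
- The bicyclo[3.2.1]octane-2,4,8-trione core is made in one operation from two acyclic pieces, the dianion of 2-methylheptane-3,5-dione and a 2,2-bis(epoxyprenyl)malonate. An intermolecular Claisen acylation and a Dieckmann closure form the six-membered trione ring (ring A) first; a 5-exo C-alkylation of the ring enolate on one epoxide then closes the cyclopentane (ring B).
- Both epoxides are (R), from Shi epoxidation of dimethyl diprenylmalonate. The malonate carbon carries two identical arms and is not a stereocentre, so an exo-selective SN2 epoxide opening sets C6 and both bridgeheads together.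
- Building blocks: dimethyl malonate and prenyl bromide; 3-methylbutan-2-one and methyl propanoate.

Assumption: lithium and sodium enolates or alkoxides formed by deprotonation are treated as forms of the numbered neutral compounds. Core numbering: C1 prenyl bridgehead, C5 methyl bridgehead, C6 carbinol-bearing carbon, C8 bridging ketone.

**Step 1**
Reactants: 1 dimethyl malonate; 2 prenyl bromide (1-bromo-3-methylbut-2-ene)
Product: 3 dimethyl 2,2-bis(3-methylbut-2-en-1-yl)propanedioate
Conditions: NaH (2.3 equiv), 2 (2.4 equiv), THF, 0 °C → reflux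
Reagents that add atoms: none
Why: Malonic ester alkylation, in which the sodium malonate enolate displaces bromide twice at the primary allylic carbon (SN2); no stereocentre is formed.

**Step 2**
Reactants: 3 dimethyl 2,2-bis(3-methylbut-2-en-1-yl)propanedioate
Product: 4 dimethyl 2,2-bis{[(2R)-3,3-dimethyloxiran-2-yl]methyl}propanedioate
Conditions: D-fructose-derived Shi ketone 1,2:4,5-di-O-isopropylidene-β-D-erythro-2,3-hexodiulo-2,6-pyranose (C12H18O6, 0.6 equiv), KHSO5 (as Oxone, 3.0 equiv), K2CO3, Bu4NHSO4 (cat.), MeCN–CH2(OMe)2–aq. Na2B4O7 buffer (pH 10.5), 0 °C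
Reagents that add atoms: Oxone (active component potassium peroxymonosulfate, KHSO5), [K+].[O-]S(=O)(=O)OO
Why: Shi asymmetric epoxidation, in which the chiral dioxirane epoxidises each trisubstituted alkene through a spiro transition state that gives the (R)-epoxide; the two events are independent, so the (R,R) isomer is statistically enriched and the minor meso isomer is the main stereo-impurity, while the hindered esters and the non-stereogenic malonate carbon are untouched.

**Step 3**
Reactants: 5 3-methylbutan-2-one; 6 methyl propanoate
Product: 7 2-methylheptane-3,5-dione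
Conditions: NaH (2.2 equiv), 6 (2.0 equiv), THF, reflux; 1 M HCl
Reagents that add atoms: none
Why: Crossed Claisen condensation, in which the methyl-side enolate of 5 is acylated by 6 and the product is drained off as its sodium β-diketonate (acylation at the methine gives a non-enolisable product and reverts); no stereocentre is formed.

**Step 4**
Reactants: 4 dimethyl 2,2-bis{[(2R)-3,3-dimethyloxiran-2-yl]methyl}propanedioate; 7 2-methylheptane-3,5-dione
Product: 10 (1S,5R,6R)-1-{[(2R)-3,3-dimethyloxiran-2-yl]methyl}-4-hydroxy-6-(2-hydroxypropan-2-yl)-5-methyl-3-(2-methylpropanoyl)bicyclo[3.2.1]oct-3-ene-2,8-dione, via triketo ester 8 (not isolated), via monocyclic trione 9 (not isolated)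
Conditions: 7 (1.1 equiv), LiN(iPr)2 (3.3 equiv), THF, −78 → 0 °C; add 4 (1.0 equiv), −78 → 20 °C, 4 h; then 60 °C, 8 h; sat. aq. NH4Cl, 0 °C; crude used at once
Reagents that add atoms: none
Why: Proposed new method: the terminal (ethyl CH2) carbanion of the dilithium dianion of 7 acylates one of the two equivalent ester groups of 4 to give 8 (closest known reaction: acylation of β-diketone dianions by esters to 1,3,5-triketones); the third equivalent of amide base keeps 8 as a dienolate whose C6 carbon closes ring A by Dieckmann condensation onto the remaining ester (closest known reaction: ketone plus dialkylmalonate double Claisen routes to 2,2-disubstituted cyclohexane-1,3,5-triones such as syncarpic acid); on heating, the C4 enolate carbon of the near-planar dianion of 9 opens one epoxide at its less substituted carbon in a 5-exo-tet, enol-exo C-alkylation that closes ring B (closest known reactions: intramolecular enolate–epoxide alkylation and C-alkylation of acylphloroglucinol polyanions); the two identical (R)-epoxide arms on the non-stereogenic quaternary carbon sit on opposite faces and offer one exo and one endo transition state, the exo one (CMe2–O turned away from the trione ring, over the bridging carbonyl) is sterically preferred, and SN2 inversion at the (R)-epoxide carbon then gives (6R) and fixes both bridgeheads in the same event.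

**Step 5**
Reactants: 10 (1S,5R,6R)-1-{[(2R)-3,3-dimethyloxiran-2-yl]methyl}-4-hydroxy-6-(2-hydroxypropan-2-yl)-5-methyl-3-(2-methylpropanoyl)bicyclo[3.2.1]oct-3-ene-2,8-dione
Product: 11 (1R,5R,6R)-4-hydroxy-6-(2-hydroxypropan-2-yl)-5-methyl-1-(3-methylbut-2-en-1-yl)-3-(2-methylpropanoyl)bicyclo[3.2.1]oct-3-ene-2,8-dione
Conditions: LiN(SiMe3)2 (2.1 equiv), THF, −78 °C; then added to WCl6/n-BuLi (1:2, 3 equiv of tungsten, premixed in THF, −78 → 20 °C), 20 °C, 2 h; sat. aq. NH4Cl, 0 °C
Reagents that add atoms: none
Why: Sharpless tungsten deoxygenation, in which the epoxide oxygen is transferred to the low-valent (formally tetravalent) tungsten chloride to give the alkene and WOCl4; the triketone and tertiary alcohol are masked as lithium enolate and alkoxide so no acid can trigger attack of the C2 enol oxygen on the epoxide, the hindered bridging ketone is inert, and no stereocentre is touched (the C1 descriptor changes from S to R only because of ligand priorities).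

**Compound list**
1 | dimethyl malonate | COC(=O)CC(=O)OC | starting material
2 | prenyl bromide (1-bromo-3-methylbut-2-ene) | CC(C)=CCBr | starting material
3 | dimethyl 2,2-bis(3-methylbut-2-en-1-yl)propanedioate | COC(=O)C(CC=C(C)C)(CC=C(C)C)C(=O)OC | intermediate
4 | dimethyl 2,2-bis{[(2R)-3,3-dimethyloxiran-2-yl]methyl}propanedioate | COC(=O)C(C[C@H]1OC1(C)C)(C[C@H]1OC1(C)C)C(=O)OC | intermediate
5 | 3-methylbutan-2-one | CC(C)C(C)=O | starting material
6 | methyl propanoate | CCC(=O)OC | starting material
7 | 2-methylheptane-3,5-dione | CCC(=O)CC(=O)C(C)C | intermediate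
8 | methyl 2,2-bis{[(2R)-3,3-dimethyloxiran-2-yl]methyl}-4,8-dimethyl-3,5,7-trioxononanoate (C4 configuration mobile) | COC(=O)C(C[C@H]1OC1(C)C)(C[C@H]1OC1(C)C)C(=O)C(C)C(=O)CC(=O)C(C)C | intermediate
9 | 3-hydroxy-6,6-bis{[(2R)-3,3-dimethyloxiran-2-yl]methyl}-4-methyl-2-(2-methylpropanoyl)cyclohex-2-ene-1,5-dione (C4 configuration mobile) | CC(C)C(=O)C1=C(O)C(C)C(=O)C(C[C@H]2OC2(C)C)(C[C@H]2OC2(C)C)C1=O | intermediate
10 | (1S,5R,6R)-1-{[(2R)-3,3-dimethyloxiran-2-yl]methyl}-4-hydroxy-6-(2-hydroxypropan-2-yl)-5-methyl-3-(2-methylpropanoyl)bicyclo[3.2.1]oct-3-ene-2,8-dione | CC1(C)O[C@@H]1C[C@@]23C[C@@H](C(C)(C)O)[C@@](C)(C2=O)C(O)=C(C(=O)C(C)C)C3=O | intermediate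
11 | (1R,5R,6R)-4-hydroxy-6-(2-hydroxypropan-2-yl)-5-methyl-1-(3-methylbut-2-en-1-yl)-3-(2-methylpropanoyl)bicyclo[3.2.1]oct-3-ene-2,8-dione | CC(C)=CC[C@@]12C[C@@H](C(C)(C)O)[C@@](C)(C1=O)C(O)=C(C(=O)C(C)C)C2=O | target

**Totals**
Total step count: 5. Longest linear sequence: 4 (steps 1, 2, 4, 5).

**Steps most likely to fail, with fallbacks**

Step 4 (three C–C bonds and two rings in one pot). The main risks are a slow intermolecular Claisen at the hindered malonate ester, attack on the epoxides before ring A is closed, and O- instead of C-alkylation in the last event. The fallback sets out from 4 and comes back at 8. One ester of 4 is saponified with LiOH (1.0 equiv, THF–H2O, 0 °C) and acidified cold to give 2,2-bis{[(2R)-3,3-dimethyloxiran-2-yl]methyl}-3-methoxy-3-oxopropanoic acid F1. 1,1′-Carbonyldiimidazole converts it into methyl 2,2-bis{[(2R)-3,3-dimethyloxiran-2-yl]methyl}-3-(1H-imidazol-1-yl)-3-oxopropanoate F2. This far more reactive acyl donor is added to the dianion of 7 at −78 °C, so that 8 can be isolated. The Dieckmann closure and epoxide opening of 8 (to 9 and then 10) are then run as a separate operation with LiN(SiMe3)2 in THF, where temperature and counter-ion can be tuned without the intermolecular step interfering.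

Step 5 (deoxygenation beside an enol that can attack the epoxide). The risk is that the C2 enol or enolate oxygen opens the spare epoxide to a fused furan or pyran before oxygen transfer to tungsten. The fallback avoids the spare epoxide altogether; it sets out from 3 and comes back at 11. Shi epoxidation with KHSO5 limited to about one equivalent gives dimethyl 2-{[(2R)-3,3-dimethyloxiran-2-yl]methyl}-2-(3-methylbut-2-en-1-yl)propanedioate F3, with 3 and 4 recovered. The same dianion cascade with 7 passes through methyl 2-{[(2R)-3,3-dimethyloxiran-2-yl]methyl}-4,8-dimethyl-2-(3-methylbut-2-en-1-yl)-3,5,7-trioxononanoate F4 and 3-hydroxy-6-{[(2R)-3,3-dimethyloxiran-2-yl]methyl}-4-methyl-6-(3-methylbut-2-en-1-yl)-2-(2-methylpropanoyl)cyclohex-2-ene-1,5-dione F5, formed as both epimers at the quaternary carbon. The epimer with the epoxide arm on the exo-capable face cyclises directly to 11. The other epimer cannot reach an exo transition state and is removed by chromatography, so this variant is capped at half of the material.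

Step 2 (double Shi epoxidation). The risks are incomplete conversion of the second alkene, ester hydrolysis at pH 10.5, and an enantiomeric excess too low for the statistical upgrade to rescue. The fallback takes the chirality from an allylic alcohol epoxidation instead; it sets out from 1 and comes back at 4. Prenol is epoxidised under Sharpless conditions (Ti(OiPr)4, D-(−)-diisopropyl tartrate, t-BuOOH, 4 Å sieves, CH2Cl2, −20 °C) to [(2R)-3,3-dimethyloxiran-2-yl]methanol F6. Tf2O and 2,6-lutidine at −78 °C give [(2R)-3,3-dimethyloxiran-2-yl]methyl trifluoromethanesulfonate F7, which is used cold. Dimethyl malonate 1 is dialkylated with F7 (2.2 equiv) and KN(SiMe3)2 (2.1 equiv) in THF at −78 → −20 °C, where triflate displacement outruns cyclopropane formation by the mono-alkylated malonate, to give 4.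

**Further compounds**
F1 | step 4 | 2,2-bis{[(2R)-3,3-dimethyloxiran-2-yl]methyl}-3-methoxy-3-oxopropanoic acid | COC(=O)C(C[C@H]1OC1(C)C)(C[C@H]1OC1(C)C)C(O)=O
F2 | step 4 | methyl 2,2-bis{[(2R)-3,3-dimethyloxiran-2-yl]methyl}-3-(1H-imidazol-1-yl)-3-oxopropanoate | COC(=O)C(C[C@H]1OC1(C)C)(C[C@H]1OC1(C)C)C(=O)n1ccnc1
F3 | step 5 | dimethyl 2-{[(2R)-3,3-dimethyloxiran-2-yl]methyl}-2-(3-methylbut-2-en-1-yl)propanedioate | COC(=O)C(CC=C(C)C)(C[C@H]1OC1(C)C)C(=O)OC
F4 | step 5 | methyl 2-{[(2R)-3,3-dimethyloxiran-2-yl]methyl}-4,8-dimethyl-2-(3-methylbut-2-en-1-yl)-3,5,7-trioxononanoate (both C2 epimers) | COC(=O)C(CC=C(C)C)(C[C@H]1OC1(C)C)C(=O)C(C)C(=O)CC(=O)C(C)C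
F5 | step 5 | 3-hydroxy-6-{[(2R)-3,3-dimethyloxiran-2-yl]methyl}-4-methyl-6-(3-methylbut-2-en-1-yl)-2-(2-methylpropanoyl)cyclohex-2-ene-1,5-dione (both C6 epimers) | CC(C)C(=O)C1=C(O)C(C)C(=O)C(CC=C(C)C)(C[C@H]2OC2(C)C)C1=O
F6 | step 2 | [(2R)-3,3-dimethyloxiran-2-yl]methanol | CC1(C)O[C@@H]1CO
F7 | step 2 | [(2R)-3,3-dimethyloxiran-2-yl]methyl trifluoromethanesulfonate | CC1(C)O[C@@H]1COS(=O)(=O)C(F)(F)F
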